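The trimethoxyphenyl ring (ring C) is built, not bought. C3′, C4′, C5′ (the three contiguous oxygen-bearing carbons) and C6′ are traced back to the carbonyl carbon, the two methoxy carbons and the CHCl carbon of a squarate-derived 4-chlorocyclobutenone, and C1′ and C2′ to a 1,1-disubstituted alkene on lactone C4. In one operation, Stille coupling (bond C1′–C6′) followed by thermal 4π opening and 6π closure (bond C2′–C3′) should deliver the 3-hydroxy-4,5-dimethoxyphenyl ring on the intact trans-lactone (ring B). The precursor is the (3R,4R)-lactone carrying the O-benzyl vanillyl group at C3 and a 2-(tributylstannyl)allyl group at C4.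

Key step: step 9

Assumption: 4-(benzyloxy)-3-methoxybenzyl alcohol, the O-benzyl ether of vanillyl alcohol, is treated as a purchasable starting material; numbering used below: ring A = vanillyl arene, ring B = lactone (O1, C2 carbonyl, C3, C4, C5), ring C = trioxygenated arene (C1′ carries the benzylic CH2).

Step 1
Reactants: 1 pent-4-ynoic acid; 2 (S)-4-benzyloxazolidin-2-one
Product: 4 (S)-4-benzyl-3-(pent-4-ynoyl)oxazolidin-2-one, via mixed pivalic anhydride 3 (not isolated)
Conditions: PivCl, Et3N, THF, −20 °C; then LiCl, 2, −20 °C to rt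
Reagents that add atoms: none
Why: N-Acylation of the oxazolidinone by a mixed pivalic anhydride under LiCl/Et3N activation is a standard way to load this auxiliary, the hindered pivaloyl carbonyl directing attack to the pentynoyl carbonyl while the alkyne is inert.

Step 2
Reactants: 4 (S)-4-benzyl-3-(pent-4-ynoyl)oxazolidin-2-one; 5 tert-butyl bromoacetate
Product: 7 tert-butyl (3R)-3-{[(4S)-4-benzyl-2-oxo-1,3-oxazolidin-3-yl]carbonyl}hex-5-ynoate, via sodium Z-enolate 6 (not isolated)
Conditions: NaN(SiMe3)2 (1.05 equiv), THF, −78 °C; then 5, −78 to −40 °C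
Reagents that add atoms: none
Why: Evans asymmetric alkylation: the chelated sodium Z-enolate is attacked by the bromoacetate on the face opposite the C4 benzyl group of the auxiliary, which sets the (R) centre that becomes lactone C4, and one equivalent of base is selective because the imide α-CH is far more acidic than the alkyne C–H.

Step 3
Reactants: 7 tert-butyl (3R)-3-{[(4S)-4-benzyl-2-oxo-1,3-oxazolidin-3-yl]carbonyl}hex-5-ynoate
Product: 9 (R)-4-(prop-2-yn-1-yl)dihydrofuran-2(3H)-one, via hydroxy ester 8 (not isolated)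
Conditions: LiBH4, THF, 0 °C to rt; aqueous work-up; then TFA, CH2Cl2, rt
Reagents that add atoms: none
Why: Reductive removal of the auxiliary by chemoselective LiBH4 reduction of the imide carbonyl (the tert-butyl ester is spared) followed by acid-mediated lactonisation of the γ-hydroxy tert-butyl ester, neither of which touches the stereocentre or the alkyne.

Step 4
Reactants: 9 (R)-4-(prop-2-yn-1-yl)dihydrofuran-2(3H)-one
Product: 10 (S)-4-[2-(tributylstannyl)prop-2-en-1-yl]dihydrofuran-2(3H)-one
Conditions: Bu3SnH (1.5 equiv), Mo(CO)3(CNtBu)3 (5 mol%), hydroquinone (10 mol%), THF, 55 °C; chromatography on Et3N-deactivated silica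
Reagents that add atoms: tributyltin hydride, CCCC[SnH](CCCC)CCCC
Why: Molybdenum-catalysed hydrostannation (syn hydrometallation) of a terminal alkyne delivers tin to the internal carbon under neutral conditions that spare the lactone; the C4 configuration is unchanged and the descriptor becomes S only because the tin-bearing branch now outranks C3.

Step 5
Reactants: 11 4-(benzyloxy)-3-methoxybenzyl alcohol
Product: 12 4-(benzyloxy)-3-methoxybenzyl bromide
Conditions: PBr3 (0.4 equiv), Et2O, 0 °C; used at once
Reagents that add atoms: phosphorus tribromide, BrP(Br)Br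
Why: Standard conversion of an electron-rich benzylic alcohol into its bromide with PBr3 (nucleophilic substitution via a phosphite ester), the product being used without chromatography.

Step 6
Reactants: 10 (S)-4-[2-(tributylstannyl)prop-2-en-1-yl]dihydrofuran-2(3H)-one; 12 4-(benzyloxy)-3-methoxybenzyl bromide
Product: 14 (3R,4R)-3-[4-(benzyloxy)-3-methoxybenzyl]-4-[2-(tributylstannyl)prop-2-en-1-yl]dihydrofuran-2(3H)-one, via lithium enolate 13 (not isolated)
Conditions: LiN(SiMe3)2 (1.05 equiv), THF, −78 °C; then 12, DMPU, −78 to −30 °C; aqueous NaH2PO4/Na2HPO4 (pH 7) work-up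
Reagents that add atoms: none
Why: Diastereoselective enolate alkylation of a β-substituted γ-butyrolactone: the benzylic bromide approaches the lithium enolate anti to the C4 side chain, so the new C3 centre is set trans (3R) by substrate control, and with the alkyne already converted into the alkenylstannane no acidic alkyne C–H competes while the C–Sn bond is inert to amide base.

Step 7
Reactants: 15 dimethyl squarate
Product: 16 4-hydroxy-2,3-dimethoxycyclobut-2-en-1-one (racemic)
Conditions: LiAlH(OtBu)3, THF, −78 °C; cold aqueous NH4Cl quench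
Reagents that add atoms: none
Why: 1,2-Reduction of one squarate carbonyl with a bulky alkoxyaluminium hydride stops at the hydroxycyclobutenone because the remaining carbonyl is a deactivated vinylogous ester, and a non-acidic quench prevents its rearrangement to the methoxycyclobutenedione.

Step 8
Reactants: 16 4-hydroxy-2,3-dimethoxycyclobut-2-en-1-one
Product: 17 4-chloro-2,3-dimethoxycyclobut-2-en-1-one (racemic)
Conditions: PPh3, CCl4, CH2Cl2, 0 °C to rt; kept cold and used promptly
Reagents that add atoms: carbon tetrachloride, ClC(Cl)(Cl)Cl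
Why: Appel chlorination converts the secondary allylic alcohol into the chloride through an alkoxyphosphonium ion under neutral, non-ionising conditions, chosen so that substitution occurs at the carbinol carbon without allylic transposition.

Step 9
Reactants: 14 (3R,4R)-3-[4-(benzyloxy)-3-methoxybenzyl]-4-[2-(tributylstannyl)prop-2-en-1-yl]dihydrofuran-2(3H)-one; 17 4-chloro-2,3-dimethoxycyclobut-2-en-1-one
Product: 21 (3R,4R)-3-[4-(benzyloxy)-3-methoxybenzyl]-4-(3-hydroxy-4,5-dimethoxybenzyl)dihydrofuran-2(3H)-one, via alkenylcyclobutenone 18 (not isolated), via dienylketene 19 (not isolated), via cyclohexadienone 20 (not isolated)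
Conditions: PdCl2(PhCN)2 (5 mol%), tri(2-furyl)phosphine (10 mol%), 17 (1.3 equiv), dioxane, 50 °C; then 100 °C
Reagents that add atoms: none
Why: Zerovalent palladium, generated in situ, adds oxidatively to the allylic C–Cl bond of 17, and transmetallation with the alkenylstannane followed by reductive elimination at the former CHCl carbon gives 18 (Stille coupling, bond C1′–C6′). At 100 °C 18 opens reversibly by conrotatory 4π electrocyclic cleavage of the C(=O)–CH bond to the dienylketene, and the (3E) isomer 19 closes by thermal disrotatory 6π electrocyclisation between the ketene carbon and the terminal CH2 (bond C2′–C3′), which forms ring C as the cyclohexadienone 20 that tautomerises to the phenol 21. The closest known reaction type is the palladium-catalysed coupling of 4-chlorocyclobutenones with alkenyl- and arylstannanes followed by thermal ring expansion to phenols. No stereocentre is created in the product: the cyclobutenone CH centre of 18 is uncontrolled and is erased on aromatisation, while C3 and C4 of the lactone are remote and see only neutral conditions. The selectivity required is regiochemical, namely bond formation at the chlorine-bearing carbon without allylic transposition and ipso instead of cine substitution at tin; the first is secured because the other allyl terminus is a fully substituted methoxy-bearing carbon next to the carbonyl, the second is helped by the weakly donating furylphosphine, which accelerates transmetallation. Once 18 has this connectivity, ring opening and closure can only give the 3-hydroxy-4,5-dimethoxy-1-alkyl arrangement.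

Step 10
Reactants: 21 (3R,4R)-3-[4-(benzyloxy)-3-methoxybenzyl]-4-(3-hydroxy-4,5-dimethoxybenzyl)dihydrofuran-2(3H)-one
Product: 22 (3R,4R)-3-[4-(benzyloxy)-3-methoxybenzyl]-4-(3,4,5-trimethoxybenzyl)dihydrofuran-2(3H)-one
Conditions: MeI, K2CO3, acetone, reflux
Reagents that add atoms: iodomethane, CI
Why: Williamson O-methylation of the only free phenol, with a carbonate base too weak to enolise or open the lactone in anhydrous acetone.

Step 11
Reactants: 22 (3R,4R)-3-[4-(benzyloxy)-3-methoxybenzyl]-4-(3,4,5-trimethoxybenzyl)dihydrofuran-2(3H)-one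
Product: 23 (3R,4R)-3-(4-hydroxy-3-methoxybenzyl)-4-(3,4,5-trimethoxybenzyl)dihydrofuran-2(3H)-one (CNP0261601.1)
Conditions: H2 (1 atm), Pd/C (10 wt% palladium on carbon), EtOAc–EtOH, rt
Reagents that add atoms: none
Why: Catalytic hydrogenolysis cleaves the benzyl aryl ether to free the C4 phenol of ring A, while the lactone, the methyl ethers and both stereocentres (neither next to a benzylic C–O bond) are inert.

Compound list

1 | pent-4-ynoic acid | C#CCCC(=O)O | starting material
2 | (S)-4-benzyloxazolidin-2-one | O=C1OC[C@H](Cc2ccccc2)N1 | starting material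
3 | pent-4-ynoic pivalic anhydride | C#CCCC(=O)OC(=O)C(C)(C)C | intermediate
4 | (S)-4-benzyl-3-(pent-4-ynoyl)oxazolidin-2-one | C#CCCC(=O)N1[C@@H](Cc2ccccc2)COC1=O | intermediate
5 | tert-butyl bromoacetate | CC(C)(C)OC(=O)CBr | starting material
6 | sodium (Z)-1-[(4S)-4-benzyl-2-oxo-1,3-oxazolidin-3-yl]pent-1-en-4-yn-1-olate | [Na+].C#CC/C=C(\[O-])N1[C@@H](Cc2ccccc2)COC1=O | intermediate
7 | tert-butyl (3R)-3-{[(4S)-4-benzyl-2-oxo-1,3-oxazolidin-3-yl]carbonyl}hex-5-ynoate | C#CC[C@H](CC(=O)OC(C)(C)C)C(=O)N1[C@@H](Cc2ccccc2)COC1=O | intermediate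
8 | tert-butyl (3R)-3-(hydroxymethyl)hex-5-ynoate | C#CC[C@H](CC(=O)OC(C)(C)C)CO | intermediate
9 | (R)-4-(prop-2-yn-1-yl)dihydrofuran-2(3H)-one | C#CC[C@H]1COC(=O)C1 | intermediate
10 | (S)-4-[2-(tributylstannyl)prop-2-en-1-yl]dihydrofuran-2(3H)-one | C=C(C[C@H]1COC(=O)C1)[Sn](CCCC)(CCCC)CCCC | intermediate
11 | 4-(benzyloxy)-3-methoxybenzyl alcohol | COc1cc(CO)ccc1OCc1ccccc1 | starting material
12 | 4-(benzyloxy)-3-methoxybenzyl bromide | COc1cc(CBr)ccc1OCc1ccccc1 | intermediate
13 | lithium (4R)-4-[2-(tributylstannyl)prop-2-en-1-yl]-4,5-dihydrofuran-2-olate | [Li+].[O-]C1=C[C@@H](CC(=C)[Sn](CCCC)(CCCC)CCCC)CO1 | intermediate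
14 | (3R,4R)-3-[4-(benzyloxy)-3-methoxybenzyl]-4-[2-(tributylstannyl)prop-2-en-1-yl]dihydrofuran-2(3H)-one | COc1cc(C[C@H]2C(=O)OC[C@@H]2CC(=C)[Sn](CCCC)(CCCC)CCCC)ccc1OCc1ccccc1 | intermediate
15 | dimethyl squarate (3,4-dimethoxycyclobut-3-ene-1,2-dione) | COC1=C(OC)C(=O)C1=O | starting material
16 | 4-hydroxy-2,3-dimethoxycyclobut-2-en-1-one (racemic) | COC1=C(OC)C(=O)C1O | intermediate
17 | 4-chloro-2,3-dimethoxycyclobut-2-en-1-one (racemic) | COC1=C(OC)C(=O)C1Cl | intermediate
18 | (3R,4R)-3-[4-(benzyloxy)-3-methoxybenzyl]-4-[2-(2,3-dimethoxy-4-oxocyclobut-2-en-1-yl)prop-2-en-1-yl]dihydrofuran-2(3H)-one (both epimers at the cyclobutenone CH) | COc1cc(C[C@H]2C(=O)OC[C@@H]2CC(=C)C2C(OC)=C(OC)C2=O)ccc1OCc1ccccc1 | intermediate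
19 | (3R,4R)-3-[4-(benzyloxy)-3-methoxybenzyl]-4-[(3E)-4,5-dimethoxy-2-methylidene-6-oxohexa-3,5-dien-1-yl]dihydrofuran-2(3H)-one | COc1cc(C[C@H]2C(=O)OC[C@@H]2CC(=C)/C=C(OC)\C(OC)=C=O)ccc1OCc1ccccc1 | intermediate
20 | (3R,4R)-3-[4-(benzyloxy)-3-methoxybenzyl]-4-[(3,4-dimethoxy-5-oxocyclohexa-1,3-dien-1-yl)methyl]dihydrofuran-2(3H)-one | COc1cc(C[C@H]2C(=O)OC[C@@H]2CC2=CC(OC)=C(OC)C(=O)C2)ccc1OCc1ccccc1 | intermediate
21 | (3R,4R)-3-[4-(benzyloxy)-3-methoxybenzyl]-4-(3-hydroxy-4,5-dimethoxybenzyl)dihydrofuran-2(3H)-one | COc1cc(C[C@H]2C(=O)OC[C@@H]2Cc2cc(O)c(OC)c(OC)c2)ccc1OCc1ccccc1 | intermediate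
22 | (3R,4R)-3-[4-(benzyloxy)-3-methoxybenzyl]-4-(3,4,5-trimethoxybenzyl)dihydrofuran-2(3H)-one | COc1cc(C[C@H]2C(=O)OC[C@@H]2Cc2cc(OC)c(OC)c(OC)c2)ccc1OCc1ccccc1 | intermediate
23 | (3R,4R)-3-(4-hydroxy-3-methoxybenzyl)-4-(3,4,5-trimethoxybenzyl)dihydrofuran-2(3H)-one | COc1cc(C[C@H]2C(=O)OC[C@@H]2Cc2cc(OC)c(OC)c(OC)c2)ccc1O | target

Total step count: 11. Longest linear sequence: 8 steps (steps 1, 2, 3, 4, 6, 9, 10, 11); step 5 and steps 7–8 are side branches.

Steps most likely to fail

Step 9. Transmetallation of the hindered 1,1-disubstituted alkenylstannane may be slow enough that protodestannylation, cine substitution or coupling at the methoxy-bearing allyl terminus takes over, so that ring C does not form or forms as a regioisomer. The fallback brings ring C in ready-made by the classical auxiliary sequence and sets out from 2. Commercial 3-(3,4,5-trimethoxyphenyl)propanoic acid is activated with PivCl/Et3N as 3-(3,4,5-trimethoxyphenyl)propanoic pivalic anhydride F1 and coupled with 2 (LiCl) to (S)-4-benzyl-3-[3-(3,4,5-trimethoxyphenyl)propanoyl]oxazolidin-2-one F2. NaN(SiMe3)2 converts this into sodium (Z)-1-[(4S)-4-benzyl-2-oxo-1,3-oxazolidin-3-yl]-3-(3,4,5-trimethoxyphenyl)prop-1-en-1-olate F3, which is alkylated with 5 to tert-butyl (3R)-3-{[(4S)-4-benzyl-2-oxo-1,3-oxazolidin-3-yl]carbonyl}-4-(3,4,5-trimethoxyphenyl)butanoate F4. LiBH4 reduction gives tert-butyl (3R)-3-(hydroxymethyl)-4-(3,4,5-trimethoxyphenyl)butanoate F5, which TFA closes to (R)-4-(3,4,5-trimethoxybenzyl)dihydrofuran-2(3H)-one F6. LiN(SiMe3)2 then gives lithium (4R)-4-(3,4,5-trimethoxybenzyl)-4,5-dihydrofuran-2-olate F7, which is alkylated with 12 trans to the C4 substituent. The sequence comes back to the route at 22, just before step 11.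

Step 8. The activated alcohol may ionise to the delocalised alkoxycyclobutenyl cation, which would let chloride enter at the methoxy-bearing terminus or demethylate the oxocarbenium ion to 3-methoxycyclobutene-1,2-dione. The fallback gives up the halide for an allylic ester that cannot ionise while it is being made. Setting out from 16, acetylation (Ac2O, pyridine, DMAP, CH2Cl2, 0 °C) should give 2,3-dimethoxy-4-oxocyclobut-2-en-1-yl acetate F8. F8 replaces 17 as the electrophile towards 14 in a palladium-catalysed allylic acetate–alkenylstannane coupling (Pd2(dba)3, LiCl, DMF, then heating). The sequence comes back to the route at 18 and continues to 21 as in step 9.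

Step 4. Tin may be delivered to the terminal alkyne carbon, which would give the linear alkenylstannane that cannot lead to ring C. The fallback replaces catalytic hydrometallation by stoichiometric stannylcupration–protonation, in which syn addition of a stannylcopper reagent to the 1-alkyne and immediate protonation by methanol place tin on the internal carbon. Setting out from 9, Me3SnCu·SMe2 (from Me3SnLi and CuBr·SMe2) in THF–MeOH at −78 °C should give (S)-4-[2-(trimethylstannyl)prop-2-en-1-yl]dihydrofuran-2(3H)-one F9. Deprotonation as in step 6 gives lithium (4R)-4-[2-(trimethylstannyl)prop-2-en-1-yl]-4,5-dihydrofuran-2-olate F10, which is alkylated with 12 to (3R,4R)-3-[4-(benzyloxy)-3-methoxybenzyl]-4-[2-(trimethylstannyl)prop-2-en-1-yl]dihydrofuran-2(3H)-one F11. F11 is coupled with 17 under the conditions of step 9 and comes back to the route at 18.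

Further compounds

F1 | step 9 | 3-(3,4,5-trimethoxyphenyl)propanoic pivalic anhydride | COc1cc(CCC(=O)OC(=O)C(C)(C)C)cc(OC)c1OC
F2 | step 9 | (S)-4-benzyl-3-[3-(3,4,5-trimethoxyphenyl)propanoyl]oxazolidin-2-one | COc1cc(CCC(=O)N2[C@@H](Cc3ccccc3)COC2=O)cc(OC)c1OC
F3 | step 9 | sodium (Z)-1-[(4S)-4-benzyl-2-oxo-1,3-oxazolidin-3-yl]-3-(3,4,5-trimethoxyphenyl)prop-1-en-1-olate | [Na+].COc1cc(C/C=C(\[O-])N2[C@@H](Cc3ccccc3)COC2=O)cc(OC)c1OC
F4 | step 9 | tert-butyl (3R)-3-{[(4S)-4-benzyl-2-oxo-1,3-oxazolidin-3-yl]carbonyl}-4-(3,4,5-trimethoxyphenyl)butanoate | COc1cc(C[C@H](CC(=O)OC(C)(C)C)C(=O)N2[C@@H](Cc3ccccc3)COC2=O)cc(OC)c1OC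
F5 | step 9 | tert-butyl (3R)-3-(hydroxymethyl)-4-(3,4,5-trimethoxyphenyl)butanoate | COc1cc(C[C@H](CC(=O)OC(C)(C)C)CO)cc(OC)c1OC
F6 | step 9 | (R)-4-(3,4,5-trimethoxybenzyl)dihydrofuran-2(3H)-one | COc1cc(C[C@H]2COC(=O)C2)cc(OC)c1OC
F7 | step 9 | lithium (4R)-4-(3,4,5-trimethoxybenzyl)-4,5-dihydrofuran-2-olate | [Li+].COc1cc(C[C@H]2COC([O-])=C2)cc(OC)c1OC
F8 | step 8 | 2,3-dimethoxy-4-oxocyclobut-2-en-1-yl acetate (racemic) | COC1=C(OC)C(=O)C1OC(C)=O
F9 | step 4 | (S)-4-[2-(trimethylstannyl)prop-2-en-1-yl]dihydrofuran-2(3H)-one | C=C(C[C@H]1COC(=O)C1)[Sn](C)(C)C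
F10 | step 4 | lithium (4R)-4-[2-(trimethylstannyl)prop-2-en-1-yl]-4,5-dihydrofuran-2-olate | [Li+].[O-]C1=C[C@@H](CC(=C)[Sn](C)(C)C)CO1
F11 | step 4 | (3R,4R)-3-[4-(benzyloxy)-3-methoxybenzyl]-4-[2-(trimethylstannyl)prop-2-en-1-yl]dihydrofuran-2(3H)-one | COc1cc(C[C@H]2C(=O)OC[C@@H]2CC(=C)[Sn](C)(C)C)ccc1OCc1ccccc1
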